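**Retrosynthetic overview**

1. The target is reached by BCl3 unmasking of its 5,7-di-O-benzyl-5''-O-methyl ether: both benzyl ethers and the chelated 5''-methyl ether fall, the 7''- and 4'-methyl ethers stay.
2. Both pyranone rings come from a one-flask double aryne annulation of the (S,S,S,S)-2,3-bis[hydroxy(4-methoxyphenyl)methyl]succinic bis(dimethylamide): ring C (O1–C8a, C4–C4a) closes first with 3,5-bis(benzyloxy)benzyne, ring C'' (O1''–C8a'', C4''–C4a'') second with 3,5-dimethoxybenzyne; rings A and A'' arrive as the arynes.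
3. Feature used: in each half O1 and the C4 carbonyl carbon are ortho neighbours on ring A (C8a, C4a) and 1,3-related through C2–C3, with the 5- and 7-oxygens meta to O1, which is the pattern left when an oxygen adds to a 3,5-dialkoxybenzyne and the aryl anion is acylated.
4. The two carbinols of the C2-symmetric diol are equivalent and could not tell two different arynes apart, so one is carried as a TBS ether and released by fluoride between the two aryne additions.
5. The diol bis-amide comes from aminolysis of the resolved exo,exo cis-fused bislactone, itself the oxidative dimer of 4-methoxycinnamic acid (all four stereocentres set there); the aryne precursors come from ortho-bromination, retro-Brook silyl shift and triflation of 3,5-dialkoxyphenols.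

Key step: step 10

Remark: the cis,cis (2S,3S,2''S,3''S) target corresponds to the (3S,3aS,6S,6aS) enantiomer of the exo,exo bislactone; the racemate is resolved on a chiral phase and the enantiomer is identified before it is carried on.

**Route**

Step 1
Reactants: 1 4-methoxycinnamic acid (two molecules)
Product: 2 rac-exo,exo-3,6-bis(4-methoxyphenyl)tetrahydro-1H,4H-furo[3,4-c]furan-1,4-dione
Conditions: Tl(OCOCF3)3 (0.55 equiv), BF3·OEt2, CF3CO2H/CH2Cl2, 0 °C
Reagents that add atoms: none
Why: One-electron oxidation of the electron-rich cinnamic acid by trivalent thallium should give a radical cation that dimerises at the carbon alpha to the carboxyl, each 4-methoxybenzylic cation being trapped by the carboxyl of the other half (oxidative dehydrodimerisation known for 4-alkoxycinnamic acids); the bicyclo[3.3.0] frame forces the cis fusion and both aryl groups take the convex face, which sets the relative configuration of all four stereocentres.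

Step 2
Reactants: 2 racemic bislactone
Product: 3 (3S,3aS,6S,6aS)-3,6-bis(4-methoxyphenyl)tetrahydro-1H,4H-furo[3,4-c]furan-1,4-dione
Conditions: preparative SFC, amylose tris(3,5-dimethylphenylcarbamate) phase, CO2/i-PrOH
Reagents that add atoms: none
Why: Chromatographic resolution of a rigid neutral racemate on a chiral stationary phase, the wanted enantiomer to be identified by anomalous-dispersion X-ray analysis or ECD comparison; this fixes the absolute sense of the four centres.

Step 3
Reactants: 3 (3S,3aS,6S,6aS)-bislactone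
Product: 4 (2S,3S)-2,3-bis[(S)-hydroxy(4-methoxyphenyl)methyl]-N,N,N',N'-tetramethylbutanediamide
Conditions: AlMe3 (5 equiv), Me2NH (2 M in THF, 5 equiv), CH2Cl2, 0 °C → rt; aq KNaC4H4O6, 0 °C
Reagents that add atoms: dimethylamine CNC
Why: Aluminium-amide aminolysis of gamma-lactones attacks only the two acyl carbons, so both rings should open with every C–O and C–H stereocentre untouched; the cold neutral work-up is meant to keep the gamma-hydroxy amides from closing back with loss of dimethylamine.

Step 4
Reactants: 4 diol bis-amide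
Product: 5 (2S,3S)-2-[(S)-(tert-butyldimethylsilyloxy)(4-methoxyphenyl)methyl]-3-[(S)-hydroxy(4-methoxyphenyl)methyl]-N,N,N',N'-tetramethylbutanediamide
Conditions: TBSOTf (1.0 equiv), 2,6-lutidine, CH2Cl2, −78 °C
Reagents that add atoms: tert-butyldimethylsilyl triflate CC(C)(C)[Si](C)(C)OS(=O)(=O)C(F)(F)F
Why: Silylation of one of two symmetry-equivalent secondary hydroxyls with one equivalent of silyl triflate; either oxygen gives the same compound because of the C2 axis, and recovered 4 and the bis-silyl ether (after desilylation) are returned to the step.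

Step 5
Reactants: 6 phloroglucinol
Product: 7 3,5-bis(benzyloxy)phenol
Conditions: BnBr (2.0 equiv), K2CO3, DMF, rt
Reagents that add atoms: benzyl bromide BrCc1ccccc1
Why: Williamson etherification with two equivalents of benzyl bromide under weak base; the reaction is statistical and the dibenzyl ether is separated from the mono- and tri-ethers.

Step 6
Reactants: 7 3,5-bis(benzyloxy)phenol
Product: 8 3,5-bis(benzyloxy)-2-bromophenol
Conditions: NBS (1.0 equiv), CH2Cl2, −78 °C
Reagents that add atoms: N-bromosuccinimide O=C1CCC(=O)N1Br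
Why: Electrophilic aromatic bromination at low temperature should go ortho to the free hydroxyl (hydrogen-bond-guided delivery, the position between the two benzyloxy groups being the more hindered), any para isomer being removed by chromatography.

Step 7
Reactants: 8 3,5-bis(benzyloxy)-2-bromophenol
Product: 11 3,5-bis(benzyloxy)-2-(trimethylsilyl)phenyl triflate, via aryl trimethylsilyl ether 9 (not isolated), via lithium 2-silylphenoxide 10 (not isolated)
Conditions: (Me3Si)2NH, THF, 65 °C, evaporate; n-BuLi, THF, −78 °C; Tf2O, −78 °C → rt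
Reagents that add atoms: hexamethyldisilazane C[Si](C)(C)N[Si](C)(C)C; triflic anhydride O=S(=O)(OS(=O)(=O)C(F)(F)F)C(F)(F)F
Why: O-silylation, bromine–lithium exchange and retro-Brook 1,3 O-to-C silyl shift should give the 2-silylphenoxide, which is triflated in the same flask; the exchange at −78 °C is faster than benzylic deprotonation, so the benzyl ethers should survive.

Step 8
Reactants: 12 3,5-dimethoxyphenol
Product: 13 2-bromo-3,5-dimethoxyphenol
Conditions: NBS (1.0 equiv), CH2Cl2, −78 °C
Reagents that add atoms: N-bromosuccinimide O=C1CCC(=O)N1Br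
Why: Hydroxyl-guided ortho-bromination as in step 6, the ortho bromide being separated from any para isomer.

Step 9
Reactants: 13 2-bromo-3,5-dimethoxyphenol
Product: 16 3,5-dimethoxy-2-(trimethylsilyl)phenyl triflate, via aryl trimethylsilyl ether 14 (not isolated), via lithium 2-silylphenoxide 15 (not isolated)
Conditions: (Me3Si)2NH, THF, 65 °C, evaporate; n-BuLi, THF, −78 °C; Tf2O, −78 °C → rt
Reagents that add atoms: hexamethyldisilazane C[Si](C)(C)N[Si](C)(C)C; triflic anhydride O=S(=O)(OS(=O)(=O)C(F)(F)F)C(F)(F)F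
Why: The same O-silylation, halogen–lithium exchange, retro-Brook shift and triflation sequence as in step 7.

Step 10
Reactants: 5 mono-TBS diol bis-amide; 11 3,5-bis(benzyloxy)-2-(trimethylsilyl)phenyl triflate; 16 3,5-dimethoxy-2-(trimethylsilyl)phenyl triflate
Product: 23 (2S,3S,2''S,3''S)-5,7-bis(benzyloxy)-5'',7''-dimethoxy-2,2''-bis(4-methoxyphenyl)-3,3''-bichromane-4,4''-dione, via potassium alkoxide 17 (not isolated), via 3,5-bis(benzyloxy)benzyne 18 (not isolated), via ring C aminal alkoxide 19 (not isolated), via desilylated dialkoxide 20 (not isolated), via 3,5-dimethoxybenzyne 21 (not isolated), via bis-aminal dialkoxide 22 (not isolated)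
Conditions: KH (1.05 equiv), THF, 0 °C; 11 (1.1 equiv), CsF (1.3 equiv), 18-crown-6, THF, 0 °C → rt; (Me2N)3S+ Me3SiF2− (TASF, 3.5 equiv), rt; 16 (1.5 equiv), rt; AcOH/NaOAc buffer (pH 5), 0 °C
Reagents that add atoms: none
Why: Proposed new method: the potassium alkoxide 17 should add to aryne 18 at the carbon meta to both benzyloxy groups, which leaves the aryl anion between the new ether oxygen and a benzyloxy group, and this anion should add 6-exo-trig to the amide carbonyl three atoms from the oxygen, closing ring C (O1–C8a and C4–C4a) as the 4-(dimethylamino)chroman-4-olate 19. Soluble fluoride from TASF then cleaves the TBS ether, and the second alkoxide 20 repeats the addition and 6-exo-trig acyl capture on aryne 21 to close ring C'' (O1''–C8a'' and C4''–C4a''), giving 22, whose two aminal carbons become the C4 and C4'' ketones in the buffered quench. The closest known reactions are the aryne annulation of salicylate esters to xanthones and the aryne insertion into the C–O bond of carboxylic acids, in which an oxygen nucleophile adds to the aryne and the aryl anion is acylated within the same molecule; an aliphatic beta-alkoxy amide has not been used in this way. No stereocentre is created or touched, since no bond at C2, C3, C2'' or C3'' is made or broken, so the (S,S,S,S) array of 5 should appear as the 2,3-cis and 2'',3''-cis rings. The step needs aryne regioselectivity, set by the alkoxy substituent next to the triple bond, six- over seven-membered closure, set by the 1,3-relation of each oxygen to its nearer amide, and a fixed order of the two arynes, set by the silyl ether, which leaves a single alkoxide while 11 is consumed (silyl transfer between the two carbinol oxygens is degenerate). Both adducts should stay as aminal alkoxides until the quench, so that no enolisable C3–H ketone is exposed to base.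

Step 11
Reactants: 23 5,7-di-O-benzyl-5''-O-methyl biflavanone
Product: 24 (2S,3S,2''S,3''S)-5,7,5''-trihydroxy-7''-methoxy-2,2''-bis(4-methoxyphenyl)-3,3''-bichromane-4,4''-dione (target)
Conditions: BCl3 (excess), C6HMe5, CH2Cl2, −78 → 0 °C; MeOH, aq NaHCO3
Reagents that add atoms: none
Why: BCl3 cleaves benzyl aryl ethers at low temperature (pentamethylbenzene traps the benzyl cation) and, through the six-membered boron chelate with the C4'' carbonyl, only the peri 5''-methyl ether among the methyl ethers; the 7''- and 4'-methoxy groups lack this chelate and should stay, and no stereocentre is involved.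

**Compound list**

1 | 4-methoxycinnamic acid | COc1ccc(/C=C/C(=O)O)cc1 | starting material
2 | rac-exo,exo-3,6-bis(4-methoxyphenyl)tetrahydro-1H,4H-furo[3,4-c]furan-1,4-dione (racemate, one enantiomer drawn) | COc1ccc([C@H]2OC(=O)[C@H]3[C@@H]2C(=O)O[C@@H]3c2ccc(OC)cc2)cc1 | intermediate
3 | (3S,3aS,6S,6aS)-3,6-bis(4-methoxyphenyl)tetrahydro-1H,4H-furo[3,4-c]furan-1,4-dione | COc1ccc([C@H]2OC(=O)[C@H]3[C@@H]2C(=O)O[C@@H]3c2ccc(OC)cc2)cc1 | intermediate
4 | (2S,3S)-2,3-bis[(S)-hydroxy(4-methoxyphenyl)methyl]-N,N,N',N'-tetramethylbutanediamide | COc1ccc([C@@H](O)[C@@H](C(=O)N(C)C)[C@H](C(=O)N(C)C)[C@H](O)c2ccc(OC)cc2)cc1 | intermediate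
5 | mono-TBS ether of 4, (S,S,S,S) | COc1ccc([C@@H](O[Si](C)(C)C(C)(C)C)[C@@H](C(=O)N(C)C)[C@H](C(=O)N(C)C)[C@H](O)c2ccc(OC)cc2)cc1 | intermediate
6 | phloroglucinol | Oc1cc(O)cc(O)c1 | starting material
7 | 3,5-bis(benzyloxy)phenol | Oc1cc(OCc2ccccc2)cc(OCc2ccccc2)c1 | intermediate
8 | 3,5-bis(benzyloxy)-2-bromophenol | Oc1cc(OCc2ccccc2)cc(OCc2ccccc2)c1Br | intermediate
9 | [3,5-bis(benzyloxy)-2-bromophenoxy]trimethylsilane | C[Si](C)(C)Oc1cc(OCc2ccccc2)cc(OCc2ccccc2)c1Br | intermediate
10 | lithium 3,5-bis(benzyloxy)-2-(trimethylsilyl)phenoxide | [Li+].[O-]c1cc(OCc2ccccc2)cc(OCc2ccccc2)c1[Si](C)(C)C | intermediate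
11 | 3,5-bis(benzyloxy)-2-(trimethylsilyl)phenyl triflate | C[Si](C)(C)c1c(OCc2ccccc2)cc(OCc2ccccc2)cc1OS(=O)(=O)C(F)(F)F | intermediate
12 | 3,5-dimethoxyphenol | COc1cc(O)cc(OC)c1 | starting material
13 | 2-bromo-3,5-dimethoxyphenol | COc1cc(O)c(Br)c(OC)c1 | intermediate
14 | (2-bromo-3,5-dimethoxyphenoxy)trimethylsilane | COc1cc(O[Si](C)(C)C)c(Br)c(OC)c1 | intermediate
15 | lithium 3,5-dimethoxy-2-(trimethylsilyl)phenoxide | [Li+].[O-]c1cc(OC)cc(OC)c1[Si](C)(C)C | intermediate
16 | 3,5-dimethoxy-2-(trimethylsilyl)phenyl triflate | COc1cc(OC)c([Si](C)(C)C)c(OS(=O)(=O)C(F)(F)F)c1 | intermediate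
17 | potassium alkoxide of 5 | COc1ccc([C@@H](O[Si](C)(C)C(C)(C)C)[C@@H](C(=O)N(C)C)[C@H](C(=O)N(C)C)[C@H]([O-])c2ccc(OC)cc2)cc1.[K+] | intermediate
18 | 3,5-bis(benzyloxy)benzyne (3,5-bis(benzyloxy)-1,2-didehydrobenzene) | C1#CC(OCc2ccccc2)=CC(OCc2ccccc2)=C1 | intermediate
19 | potassium (2S,3S)-5,7-bis(benzyloxy)-3-[(1S,2S)-2-(tert-butyldimethylsilyloxy)-1-(dimethylcarbamoyl)-2-(4-methoxyphenyl)ethyl]-4-(dimethylamino)-2-(4-methoxyphenyl)chroman-4-olate (C4 unassigned) | COc1ccc([C@H]2Oc3cc(OCc4ccccc4)cc(OCc4ccccc4)c3C([O-])(N(C)C)[C@H]2[C@H](C(=O)N(C)C)[C@H](O[Si](C)(C)C(C)(C)C)c2ccc(OC)cc2)cc1.[K+] | intermediate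
20 | desilylated dialkoxide of 19 (potassium and tris(dimethylamino)sulfonium counter-ions) | COc1ccc([C@H]2Oc3cc(OCc4ccccc4)cc(OCc4ccccc4)c3C([O-])(N(C)C)[C@H]2[C@H](C(=O)N(C)C)[C@H]([O-])c2ccc(OC)cc2)cc1.[K+].CN(C)[S+](N(C)C)N(C)C | intermediate
21 | 3,5-dimethoxybenzyne (3,5-dimethoxy-1,2-didehydrobenzene) | C1#CC(OC)=CC(OC)=C1 | intermediate
22 | (2S,3S,2''S,3''S)-5,7-bis(benzyloxy)-4,4''-bis(dimethylamino)-5'',7''-dimethoxy-2,2''-bis(4-methoxyphenyl)-3,3''-bichromane-4,4''-diolate (C4, C4'' unassigned; potassium and tris(dimethylamino)sulfonium counter-ions) | COc1ccc([C@H]2Oc3cc(OCc4ccccc4)cc(OCc4ccccc4)c3C([O-])(N(C)C)[C@H]2[C@@H]2C([O-])(N(C)C)c3c(OC)cc(OC)cc3O[C@@H]2c2ccc(OC)cc2)cc1.[K+].CN(C)[S+](N(C)C)N(C)C | intermediate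
23 | (2S,3S,2''S,3''S)-5,7-bis(benzyloxy)-5'',7''-dimethoxy-2,2''-bis(4-methoxyphenyl)-3,3''-bichromane-4,4''-dione | COc1ccc([C@H]2Oc3cc(OCc4ccccc4)cc(OCc4ccccc4)c3C(=O)[C@H]2[C@@H]2C(=O)c3c(OC)cc(OC)cc3O[C@@H]2c2ccc(OC)cc2)cc1 | intermediate
24 | (2S,3S,2''S,3''S)-5,7,5''-trihydroxy-7''-methoxy-2,2''-bis(4-methoxyphenyl)-3,3''-bichromane-4,4''-dione | COc1ccc([C@H]2Oc3cc(O)cc(O)c3C(=O)[C@H]2[C@@H]2C(=O)c3c(O)cc(OC)cc3O[C@@H]2c2ccc(OC)cc2)cc1 | target

**Step count and risks**

Total step count: 11. Longest linear sequence: 6 (steps 1, 2, 3, 4, 10, 11).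

Steps most likely to fail:

1. Step 10 (proposed new method). The aryl anion may be protonated, or may take the C3 hydrogen by 1,5-transfer with loss of the aryloxide, before it reaches the amide carbonyl. The beta-alkoxide may fragment by retro-aldol cleavage. The silyl ether may be lost or moved too early, so that the order of the two arynes is blurred. Fallback with known chemistry, setting out from 5 and returning at 23: the aryne from 11 is used only for O-arylation with protonation of the aryl anion (CsF, MeCN, aryne O–H insertion) to give the 3,5-bis(benzyloxy)phenyl ether F1. Bu4NF removes the silyl group to give the alcohol F2, and a second O-arylation with the aryne from 16 gives the bis(aryl ether) bis-amide F3. Both rings are then closed by electrophilic amide activation (Tf2O, 2-fluoropyridine, CH2Cl2) and intramolecular Friedel–Crafts (Vilsmeier–Haack-type) acylation ortho to each ether oxygen, the two ortho positions of each ring being equivalent; hydrolysis of the iminium ions gives 23.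

2. Step 11. The Lewis acid may ionise the 4-methoxybenzylic C2–O1 and C2''–O1'' bonds (ring opening, epimerisation to the trans rings), the benzyl cation may alkylate the phloroglucinol ring, or the 7''-methyl ether may be partly cleaved. Fallback setting out from 23 and returning at 24: neutral hydrogenolysis (H2, Pd/C, EtOAc/MeOH) gives the 5,7-dihydroxy-5'',7''-dimethoxy biflavanone F4, and chelation-controlled demethylation of the peri 5''-methyl ether with MgI2·OEt2 gives 24.

3. Step 3. The second lactone may open slowly, the gamma-hydroxy amides may close back with loss of dimethylamine on work-up, or the aluminium reagent may ionise a benzylic C–O bond. Fallback setting out from 3 and returning at 5, without passing through 4: Me2NH alone (THF, 0 °C) opens only the first, strained lactone to the hydroxy lactone amide F5. Silylation (TBSOTf, 2,6-lutidine) gives the silyl ether F6, and aluminium-amide aminolysis (AlMe3, Me2NH) of the remaining lactone gives 5 directly, which also replaces the statistical silylation of step 4.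

**Further compounds**

F1 | step 10 | (2S,3S)-2-[(S)-[3,5-bis(benzyloxy)phenoxy](4-methoxyphenyl)methyl]-3-[(S)-(tert-butyldimethylsilyloxy)(4-methoxyphenyl)methyl]-N,N,N',N'-tetramethylbutanediamide | COc1ccc([C@@H](O[Si](C)(C)C(C)(C)C)[C@@H](C(=O)N(C)C)[C@H](C(=O)N(C)C)[C@H](Oc2cc(OCc3ccccc3)cc(OCc3ccccc3)c2)c2ccc(OC)cc2)cc1
F2 | step 10 | (2S,3S)-2-[(S)-[3,5-bis(benzyloxy)phenoxy](4-methoxyphenyl)methyl]-3-[(S)-hydroxy(4-methoxyphenyl)methyl]-N,N,N',N'-tetramethylbutanediamide | COc1ccc([C@@H](O)[C@@H](C(=O)N(C)C)[C@H](C(=O)N(C)C)[C@H](Oc2cc(OCc3ccccc3)cc(OCc3ccccc3)c2)c2ccc(OC)cc2)cc1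
F3 | step 10 | (2S,3S)-2-[(S)-[3,5-bis(benzyloxy)phenoxy](4-methoxyphenyl)methyl]-3-[(S)-(3,5-dimethoxyphenoxy)(4-methoxyphenyl)methyl]-N,N,N',N'-tetramethylbutanediamide | COc1ccc([C@@H](Oc2cc(OC)cc(OC)c2)[C@@H](C(=O)N(C)C)[C@H](C(=O)N(C)C)[C@H](Oc2cc(OCc3ccccc3)cc(OCc3ccccc3)c2)c2ccc(OC)cc2)cc1
F4 | step 11 | (2S,3S,2''S,3''S)-5,7-dihydroxy-5'',7''-dimethoxy-2,2''-bis(4-methoxyphenyl)-3,3''-bichromane-4,4''-dione | COc1ccc([C@H]2Oc3cc(O)cc(O)c3C(=O)[C@H]2[C@@H]2C(=O)c3c(OC)cc(OC)cc3O[C@@H]2c2ccc(OC)cc2)cc1
F5 | step 3 | (2S,3S,4S)-4-[(S)-hydroxy(4-methoxyphenyl)methyl]-2-(4-methoxyphenyl)-N,N-dimethyl-5-oxooxolane-3-carboxamide | COc1ccc([C@@H](O)[C@H]2C(=O)O[C@H](c3ccc(OC)cc3)[C@H]2C(=O)N(C)C)cc1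
F6 | step 3 | (2S,3S,4S)-4-[(S)-(tert-butyldimethylsilyloxy)(4-methoxyphenyl)methyl]-2-(4-methoxyphenyl)-N,N-dimethyl-5-oxooxolane-3-carboxamide | COc1ccc([C@@H](O[Si](C)(C)C(C)(C)C)[C@H]2C(=O)O[C@H](c3ccc(OC)cc3)[C@H]2C(=O)N(C)C)cc1
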